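**Plan**

1. Retrosynthesis: the five benzyl ethers come off last. The C3–OH and C4–H bonds are cut as a syn hydration of a C3=C4 double bond, which leads back to a 2,4-diaryl-2H-chromene.
2. The pyran ring C is cut at O1–C2 and C2–C3 together, giving the B-ring aryl aldehyde and an A-ring phenol that carries a 1,1-diarylethene. The feature that allows this: C2 is at the aldehyde oxidation level between O1 of ring A and ring B, and C4 carries two aryl groups (rings A and D), so the ethene is a strong π-nucleophile.
3. The diarylethene is cut at the C4–ring D bond to an aryllithium (from 2-methoxyresorcinol) and 4'-benzyloxy-2'-hydroxyacetophenone.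
4. Forward: rings A and D are joined at the future C4 (steps 1–5), ring C is closed onto the B-ring aldehyde (step 6), then the alkene is hydrated and the benzyl groups removed (steps 7, 8).
5. Stereochemistry: C2 comes from the chiral Brønsted acid in step 6; C3 and C4 come from syn hydroboration on the face anti to the C2 aryl group in step 7.

Key step: step 6

Assumption: the sense of induction of the chiral acid cannot be predicted for this new reaction. The catalyst enantiomer that gives the (S)-chromene is to be established in a test run.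

**Route**

Step 1
Reactants: 1 2',4'-dihydroxyacetophenone
Product: 2 1-[4-(benzyloxy)-2-hydroxyphenyl]ethan-1-one
Conditions: BnBr (1.05 equiv), K2CO3, acetone, reflux
Reagents that add atoms: benzyl bromide, BrCc1ccccc1
Why: Williamson etherification should occur only at the 4'-OH, because the 2'-OH is held in a hydrogen bond to the ketone and is far less nucleophilic.

Step 2
Reactants: 3 2-methoxyresorcinol
Product: 4 1,3-bis(benzyloxy)-2-methoxybenzene
Conditions: BnBr (2.3 equiv), K2CO3, DMF, 60 °C
Reagents that add atoms: benzyl bromide, BrCc1ccccc1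
Why: Double Williamson etherification of the two equivalent phenols is unambiguous.

Step 3
Reactants: 4 1,3-bis(benzyloxy)-2-methoxybenzene
Product: 5 1,3-bis(benzyloxy)-4-bromo-2-methoxybenzene
Conditions: NBS (1.0 equiv), MeCN, 0 °C to rt
Reagents that add atoms: N-bromosuccinimide, O=C1CCC(=O)N1Br
Why: Electrophilic aromatic bromination should go to C4, which is para to one benzyloxy group and ortho to the other, whereas C5 is meta to both and activated only by the flanked, twisted methoxy group; one equivalent limits dibromination.

Step 4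
Reactants: 5 1,3-bis(benzyloxy)-4-bromo-2-methoxybenzene (2.3 equiv); 2 1-[4-(benzyloxy)-2-hydroxyphenyl]ethan-1-one
Product: 7 5-(benzyloxy)-2-{1-[2,4-bis(benzyloxy)-3-methoxyphenyl]-1-hydroxyethyl}phenol (racemic), via aryllithium 6 (not isolated)
Conditions: n-BuLi (2.3 equiv), THF, −78 °C; then 2, −78 to 0 °C; sat. aq. NH4Cl
Reagents that add atoms: none
Why: Bromine–lithium exchange at −78 °C is faster than benzylic deprotonation, the first equivalent of 6 removes the phenol proton (and returns as recyclable 4), and the second adds 1,2 to the ketone (aryllithium addition to a ketone); the new carbinol centre is racemic and is destroyed in step 5.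

Step 5
Reactants: 7 5-(benzyloxy)-2-{1-[2,4-bis(benzyloxy)-3-methoxyphenyl]-1-hydroxyethyl}phenol
Product: 8 5-(benzyloxy)-2-{1-[2,4-bis(benzyloxy)-3-methoxyphenyl]ethenyl}phenol
Conditions: PPTS (10 mol %), toluene, 50 °C
Reagents that add atoms: none
Why: E1 dehydration through the diaryl cation stabilised as a protonated o-quinone methide should be easy under weak acid, and only the methyl group offers β-hydrogens, so only the 1,1-diarylethene can form.

Step 6
Reactants: 8 5-(benzyloxy)-2-{1-[2,4-bis(benzyloxy)-3-methoxyphenyl]ethenyl}phenol; 9 3,4-bis(benzyloxy)benzaldehyde (1.5 equiv)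
Product: 11 (2S)-7-(benzyloxy)-4-[2,4-bis(benzyloxy)-3-methoxyphenyl]-2-[3,4-bis(benzyloxy)phenyl]-2H-chromene, via allylic alcohol 10 (not isolated)
Conditions: 3,3'-bis(2,4,6-triisopropylphenyl)-BINOL N-triflylphosphoramide (10 mol %, enantiomer chosen for the 2S configuration of 11), 5 Å MS, toluene, −40 °C, slow addition of 8 to 9 and catalyst; Et3N quench at −40 °C
Reagents that add atoms: none
Why: Proposed new method: the strong chiral acid activates aldehyde 9 as its O-protonated oxocarbenium ion (the phenol-bound, hemiacetal-derived ion would react in the same sense), and the CH2 terminus of the electron-rich diarylethene attacks it in a Prins C–C bond formation (C2–C3) that leaves a doubly benzylic, o-quinone-methide-stabilised cation at C4; proton loss gives allylic alcohol 10, which ionises with loss of water to a 1,3-diarylallyl cation paired with the chiral anion. The closest known reactions are the strong-chiral-acid-catalysed intermolecular Prins and carbonyl–ene additions of alkenes to aldehydes and the chiral N-triflylphosphoramide-catalysed cyclisation of phenol-bearing 1,3-diarylallyl alcohols to 2,4-diaryl-2H-chromenes; merging the two in one flask from a vinylphenol and an aldehyde is what is new. The pyran ring closes by 6-endo attack of the phenol oxygen on the C2 terminus of the allyl cation (formally an oxa-6π closure of the protonated vinyl o-quinone methide), forming O1–C2. C2 is the only stereocentre made and is set in this C–O closure by the chiral phosphoramide anion, which is hydrogen-bonded to the phenol OH and shields one face of the planar cation (catalyst control). The step needs ring closure to outrun dimerisation of 8, Friedel–Crafts or indene-forming capture of the cation and re-ionisation of the product at C2–O1; the ortho OH placed for six-membered closure, the para-benzyloxy groups on both C4 aryl rings that keep the alkene nucleophilic in the cold, slow addition of 8 to excess 9 and the cold amine quench should secure this.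

Step 7
Reactants: 11 (2S)-7-(benzyloxy)-4-[2,4-bis(benzyloxy)-3-methoxyphenyl]-2-[3,4-bis(benzyloxy)phenyl]-2H-chromene
Product: 12 (2R,3S,4S)-7-(benzyloxy)-4-[2,4-bis(benzyloxy)-3-methoxyphenyl]-2-[3,4-bis(benzyloxy)phenyl]-3,4-dihydro-2H-chromen-3-ol (2,3-trans-3,4-trans; C2 and C4 aryl groups cis)
Conditions: BH3·THF (3 equiv), THF, 0 °C to rt; then 3 M NaOH, 30% H2O2, 0 °C
Reagents that add atoms: hydrogen peroxide, OO
Why: Hydroboration–oxidation should place boron on C3 (the less substituted alkene carbon) and hydrogen on C4 in a syn addition on the face anti to the C2 aryl group, and oxidation with retention then gives the 3-OH trans to both aryl groups; the C2 descriptor changes from S to R only because the CIP priorities change, and the same holds for C4 (S here, R in the target).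

Step 8
Reactants: 12 (2R,3S,4S)-7-(benzyloxy)-4-[2,4-bis(benzyloxy)-3-methoxyphenyl]-2-[3,4-bis(benzyloxy)phenyl]-3,4-dihydro-2H-chromen-3-ol
Product: 13 (2R,3S,4R)-2-(3,4-dihydroxyphenyl)-4-(2,4-dihydroxy-3-methoxyphenyl)-3,4-dihydro-2H-chromene-3,7-diol (CNP0124388.1)
Conditions: H2 (1 atm), 20% Pd(OH)2/C, THF/MeOH, rt
Reagents that add atoms: none
Why: Hydrogenolysis of the five benzyl ethers is the standard end-game for benzylated flavan-3-ols, in which the cyclic C2–O1 benzylic ether survives at room temperature and no stereocentre is touched.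

**Compound list**

1 | 2',4'-dihydroxyacetophenone | CC(=O)c1ccc(O)cc1O | starting material
2 | 1-[4-(benzyloxy)-2-hydroxyphenyl]ethan-1-one | CC(=O)c1ccc(OCc2ccccc2)cc1O | intermediate
3 | 2-methoxyresorcinol | COc1c(O)cccc1O | starting material
4 | 1,3-bis(benzyloxy)-2-methoxybenzene | COc1c(OCc2ccccc2)cccc1OCc1ccccc1 | intermediate
5 | 1,3-bis(benzyloxy)-4-bromo-2-methoxybenzene | COc1c(OCc2ccccc2)ccc(Br)c1OCc1ccccc1 | intermediate
6 | [2,4-bis(benzyloxy)-3-methoxyphenyl]lithium | [Li]c1ccc(OCc2ccccc2)c(OC)c1OCc1ccccc1 | intermediate (not isolated)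
7 | 5-(benzyloxy)-2-{1-[2,4-bis(benzyloxy)-3-methoxyphenyl]-1-hydroxyethyl}phenol (racemic) | COc1c(OCc2ccccc2)ccc(C(C)(O)c2ccc(OCc3ccccc3)cc2O)c1OCc1ccccc1 | intermediate
8 | 5-(benzyloxy)-2-{1-[2,4-bis(benzyloxy)-3-methoxyphenyl]ethenyl}phenol | COc1c(OCc2ccccc2)ccc(C(=C)c2ccc(OCc3ccccc3)cc2O)c1OCc1ccccc1 | intermediate
9 | 3,4-bis(benzyloxy)benzaldehyde | O=Cc1ccc(OCc2ccccc2)c(OCc2ccccc2)c1 | starting material
10 | 5-(benzyloxy)-2-{1-[2,4-bis(benzyloxy)-3-methoxyphenyl]-3-[3,4-bis(benzyloxy)phenyl]-3-hydroxyprop-1-en-1-yl}phenol (stereoisomer mixture, erased on ionisation) | COc1c(OCc2ccccc2)ccc(C(=CC(O)c2ccc(OCc3ccccc3)c(OCc3ccccc3)c2)c2ccc(OCc3ccccc3)cc2O)c1OCc1ccccc1 | intermediate (not isolated)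
11 | (2S)-7-(benzyloxy)-4-[2,4-bis(benzyloxy)-3-methoxyphenyl]-2-[3,4-bis(benzyloxy)phenyl]-2H-chromene | COc1c(OCc2ccccc2)ccc(C2=C[C@@H](c3ccc(OCc4ccccc4)c(OCc4ccccc4)c3)Oc3cc(OCc4ccccc4)ccc32)c1OCc1ccccc1 | intermediate
12 | (2R,3S,4S)-7-(benzyloxy)-4-[2,4-bis(benzyloxy)-3-methoxyphenyl]-2-[3,4-bis(benzyloxy)phenyl]-3,4-dihydro-2H-chromen-3-ol | COc1c(OCc2ccccc2)ccc([C@@H]2c3ccc(OCc4ccccc4)cc3O[C@H](c3ccc(OCc4ccccc4)c(OCc4ccccc4)c3)[C@H]2O)c1OCc1ccccc1 | intermediate
13 | (2R,3S,4R)-2-(3,4-dihydroxyphenyl)-4-(2,4-dihydroxy-3-methoxyphenyl)-3,4-dihydro-2H-chromene-3,7-diol | COc1c(O)ccc([C@@H]2c3ccc(O)cc3O[C@H](c3ccc(O)c(O)c3)[C@H]2O)c1O | target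

**Count**

Total steps: 8. Longest linear sequence: 7 steps (3 → 4 → 5 → 7 → 8 → 11 → 12 → 13).

**Steps most likely to fail**

Step 6 (proposed new method). The Prins C–C bond formation with the electron-rich, weakly electrophilic aldehyde may be too slow at a temperature where the product is configurationally stable. Acid-promoted dimerisation of the vinylphenol, hydride-transfer loss of the chromene to a benzopyrylium salt, or racemisation by re-ionisation at C2–O1 could then take over. The fallback uses known chemistry and reaches the same allyl cation from a preformed alcohol. It sets out from 2 and 9: Claisen–Schmidt condensation (KOH, EtOH, rt) gives (2E)-1-[4-(benzyloxy)-2-hydroxyphenyl]-3-[3,4-bis(benzyloxy)phenyl]prop-2-en-1-one F1. 1,2-Addition of aryllithium 6 (made from 5 as in step 4, with one extra equivalent for the phenol) in THF at −78 °C gives the racemic tertiary allylic alcohol 5-(benzyloxy)-2-{(2E)-1-[2,4-bis(benzyloxy)-3-methoxyphenyl]-3-[3,4-bis(benzyloxy)phenyl]-1-hydroxyprop-2-en-1-yl}phenol F2. F2 is cyclised with the same chiral N-triflylphosphoramide, its enantiomer chosen for (2S)-11, in toluene at low temperature, which is the established enantioselective intramolecular allylic etherification to 2,4-diaryl-2H-chromenes. The route is rejoined at 11.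

Step 7. Borane may discriminate the two faces incompletely (addition syn to the C2 aryl group), or the hindered alkene may react sluggishly, allowing β-elimination of the β-aryloxy borane.

Step 4. The basic aryllithium may enolise the methyl ketone of the lithium phenoxide instead of adding to it, returning 2 after work-up. The fallback replaces carbonyl addition by a cross-coupling. It sets out from 2: condensation with tosylhydrazide (MeOH, 60 °C) gives the N-tosylhydrazone N'-{(1E)-1-[4-(benzyloxy)-2-hydroxyphenyl]ethylidene}-4-methylbenzenesulfonohydrazide F3. Barluenga coupling of F3 with bromide 5 (Pd2(dba)3, XPhos, LiOtBu in excess, dioxane, 100 °C) proceeds by migratory insertion of the palladium carbene and β-hydride elimination from the methyl group, giving the 1,1-diarylethene directly. The route is rejoined at 8, bypassing 6 and 7.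

**Further compounds**

F1 | step 6 | (2E)-1-[4-(benzyloxy)-2-hydroxyphenyl]-3-[3,4-bis(benzyloxy)phenyl]prop-2-en-1-one | O=C(/C=C/c1ccc(OCc2ccccc2)c(OCc2ccccc2)c1)c1ccc(OCc2ccccc2)cc1O
F2 | step 6 | 5-(benzyloxy)-2-{(2E)-1-[2,4-bis(benzyloxy)-3-methoxyphenyl]-3-[3,4-bis(benzyloxy)phenyl]-1-hydroxyprop-2-en-1-yl}phenol (racemic) | COc1c(OCc2ccccc2)ccc(C(O)(/C=C/c2ccc(OCc3ccccc3)c(OCc3ccccc3)c2)c2ccc(OCc3ccccc3)cc2O)c1OCc1ccccc1
F3 | step 4 | N'-{(1E)-1-[4-(benzyloxy)-2-hydroxyphenyl]ethylidene}-4-methylbenzenesulfonohydrazide | C/C(=N\NS(=O)(=O)c1ccc(C)cc1)c1ccc(OCc2ccccc2)cc1O
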